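**Retrosynthetic overview**
- The target comes from hydrolysis of two dimethyl acetals (C11, C12); the coumarate is built by acylation of the 1β-alcohol with acryloyl chloride and Heck coupling with 4-iodophenol; the 1β-alcohol comes from hydroxyl-directed reduction of a C1 ketone.
- Ring B is closed last, by ring-closing metathesis (C7=C8) between an allyl group on C5 and a methylidene on C8.
- Key step: a semipinacol 1,2-methyl shift (C1 to C10) in a syn-epoxy alcohol makes the C10 quaternary centre anti to the C5 hydroxyl (the trans ring fusion). Addition of a carbon nucleophile to a C5 ketone would be expected to give the other C5 epimer.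
- The epoxy alcohol comes from a 2,3-disubstituted 4,4-dimethylcyclohexenone by catalytic asymmetric methyl addition and directed epoxidation; the enone comes from a vinylogous ester by α′-dimethylation, Stork–Danheiser allylation, α-methylenation and acetalization.
- C9 is set first, by organocatalytic Michael addition of cyclohexane-1,3-dione to fumaraldehyde mono-acetal. Ring order: ring A (from the dione), a temporary pyran, then ring B.

Assumption: acetal methyl groups are protecting-group atoms and are not counted in the size of a starting material; atom labels C1–C12 follow drimane numbering of the target, and α/β are the faces of its decalin (β = face of the C10 methyl).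

Step 1
Reactants: 1 cyclohexane-1,3-dione; 2 (E)-4,4-dimethoxybut-2-enal
Product: 4 (4S)-4-(dimethoxymethyl)-2-methoxy-2,3,4,6,7,8-hexahydro-5H-chromen-5-one, via lactol 3 (not isolated)
Conditions: (R)-α,α-diphenylprolinol TMS ether (10 mol%), PhCO2H (10 mol%), CH2Cl2, 0 °C → rt; then MeOH (5 equiv), PPTS (5 mol%), 4 Å MS, rt
Reagents that add atoms: methanol (CO)
Why: Iminium-catalysed Michael addition of the dione enol to the enal face left open by the (R)-catalyst sets C9, and the adduct closes to a lactol whose O-methylation gives a cyclic mixed acetal that both masks the C12 aldehyde and serves as the vinylogous ester for step 3 (organocatalytic Michael addition, acetalization).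

Step 2
Reactants: 4 (4S)-4-(dimethoxymethyl)-2-methoxy-2,3,4,6,7,8-hexahydro-5H-chromen-5-one
Product: 6 (4S)-4-(dimethoxymethyl)-2-methoxy-6,6-dimethyl-2,3,4,6,7,8-hexahydro-5H-chromen-5-one, via monomethyl ketone 5 (not isolated)
Conditions: LiN(iPr)2 (1.1 equiv), THF, −78 °C, MeI; then LiN(iPr)2 (1.2 equiv), −78 °C, MeI, → 0 °C (one flask)
Reagents that add atoms: iodomethane (CI)
Why: Kinetic α′-deprotonation of a vinylogous ester (Stork–Danheiser alkylation) occurs only at the CH2 next to the ketone, so both methyl groups go to C4 beside the carbonyl that becomes C5, and C9 is untouched.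

Step 3
Reactants: 6 (4S)-4-(dimethoxymethyl)-2-methoxy-6,6-dimethyl-2,3,4,6,7,8-hexahydro-5H-chromen-5-one
Product: 8 3-allyl-2-[(2S)-1,1-dimethoxy-4-oxobutan-2-yl]-4,4-dimethylcyclohex-2-en-1-one, via tertiary carbinol 7 (not isolated)
Conditions: allylMgBr (1.5 equiv), THF, −78 → 0 °C; then 5% aq. oxalic acid, THF, 0 °C
Reagents that add atoms: allylmagnesium bromide (C=CC[Mg]Br); water (O)
Why: The Grignard reagent adds 1,2 to the only ketone (C5), and mild acid then causes the Stork–Danheiser allylic transposition, which moves the carbonyl to C1, leaves the allyl group (C6–C7) on C5 and opens the pyran to free the C12 aldehyde while the C11 dimethyl acetal stays.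

Step 4
Reactants: 8 3-allyl-2-[(2S)-1,1-dimethoxy-4-oxobutan-2-yl]-4,4-dimethylcyclohex-2-en-1-one
Product: 9 (3S)-3-(2-allyl-3,3-dimethyl-6-oxocyclohex-1-en-1-yl)-4,4-dimethoxy-2-methylidenebutanal
Conditions: 37% aq. HCHO, pyrrolidine (10 mol%), EtCO2H (10 mol%), i-PrOH, 45 °C
Reagents that add atoms: formaldehyde (C=O)
Why: Amine-catalysed Mannich condensation and elimination (organocatalytic α-methylenation) acts on the only enolisable aldehyde and turns C8 into the 1,1-disubstituted alkene needed for ring closure, while the non-acidic C9 centre is kept.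

Step 5
Reactants: 9 (3S)-3-(2-allyl-3,3-dimethyl-6-oxocyclohex-1-en-1-yl)-4,4-dimethoxy-2-methylidenebutanal
Product: 10 3-allyl-4,4-dimethyl-2-[(2S)-1,1,4,4-tetramethoxy-3-methylidenebutan-2-yl]cyclohex-2-en-1-one
Conditions: HC(OMe)3, MeOH, CeCl3·7H2O (5 mol%), rt
Reagents that add atoms: trimethyl orthoformate (COC(OC)OC)
Why: Lewis-acid-catalysed acetalization (Luche-type) masks the enal so that C11 and C12 are both dimethyl acetals, which are inert to the organozinc, peroxide, metathesis, hydride and Heck steps that follow.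

Step 6
Reactants: 10 3-allyl-4,4-dimethyl-2-[(2S)-1,1,4,4-tetramethoxy-3-methylidenebutan-2-yl]cyclohex-2-en-1-one
Product: 12 (1S,2S,6R)-6-allyl-2,5,5-trimethyl-1-[(2S)-1,1,4,4-tetramethoxy-3-methylidenebutan-2-yl]-7-oxabicyclo[4.1.0]heptan-2-ol, via tertiary allylic alcohol 11 (not isolated)
Conditions: ZnMe2 (3 equiv), Ti(OiPr)4 (1.2 equiv), trans-cyclohexane-1,2-diamine bis(hydroxycamphorsulfonamide) ligand (10 mol%, enantiomer giving Re-face attack), toluene–hexane, rt; then TBHP (decane), 0 °C
Reagents that add atoms: dimethylzinc (C[Zn]C); tert-butyl hydroperoxide (CC(C)(C)OO)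
Why: Ligand-accelerated, titanium-mediated enantioselective 1,2-addition of methyl to the Re face of the C1 ketone (catalyst control) sets C1 as S, and the metal alkoxide then directs the peroxide to the same face of the C5=C10 alkene (hydroxyl-directed syn epoxidation), which fixes the oxygen on the α face at C5 and C10.

Step 7
Reactants: 12 (1S,2S,6R)-6-allyl-2,5,5-trimethyl-1-[(2S)-1,1,4,4-tetramethoxy-3-methylidenebutan-2-yl]-7-oxabicyclo[4.1.0]heptan-2-ol
Product: 13 (2R,3R)-3-allyl-3-hydroxy-2,4,4-trimethyl-2-[(2S)-1,1,4,4-tetramethoxy-3-methylidenebutan-2-yl]cyclohexan-1-one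
Conditions: BF3·OEt2 (0.3 equiv), CH2Cl2, −78 °C, 15 min; Et3N quench
Reagents that add atoms: none
Why: Proposed new method: a Lewis-acid-triggered semipinacol 1,2-methyl shift in a fully substituted syn-2,3-epoxy tertiary alcohol, in which boron on the epoxide oxygen weakens the C10–O bond, the C1 methyl (pseudo-axial, on the face opposite the epoxide and antiperiplanar to that bond) migrates to C10 with inversion there as C1 collapses to the ketone and the oxygen stays on C5, so the C10 methyl (β) and the C5 hydroxyl (α) are set anti in one stereospecific event; the closest known reaction type is the Suzuki–Tsuchihashi-type semipinacol rearrangement of syn-epoxy alcohols from trisubstituted cyclohexene oxides with alkyl migration, not yet shown for a tetrasubstituted epoxide with methyl as the migrating group and acetal-bearing neighbours.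

Step 8
Reactants: 13 (2R,3R)-3-allyl-3-hydroxy-2,4,4-trimethyl-2-[(2S)-1,1,4,4-tetramethoxy-3-methylidenebutan-2-yl]cyclohexan-1-one
Product: 14 (4aR,8S,8aR)-7,8-bis(dimethoxymethyl)-4a-hydroxy-4,4,8a-trimethyl-3,4,4a,5,8,8a-hexahydronaphthalen-1(2H)-one
Conditions: second-generation Hoveyda–Grubbs catalyst (5 mol%), toluene, 80 °C
Reagents that add atoms: none
Why: Ring-closing metathesis between the allyl group on C5 and the methylidene on C8 closes ring B as the trisubstituted Δ7 cyclohexene, and because the two chains were placed by step 7 with the methyl and hydroxyl anti, the ring fusion is trans and no stereocentre is touched.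

Step 9
Reactants: 14 (4aR,8S,8aR)-7,8-bis(dimethoxymethyl)-4a-hydroxy-4,4,8a-trimethyl-3,4,4a,5,8,8a-hexahydronaphthalen-1(2H)-one
Product: 15 (1R,4aR,8R,8aS)-7,8-bis(dimethoxymethyl)-4,4,8a-trimethyl-1,2,3,4,4a,5,8,8a-octahydronaphthalene-1,4a-diol
Conditions: Me4NBH(OAc)3 (5 equiv), MeCN–AcOH (1:1), −30 °C
Reagents that add atoms: none
Why: In this Evans–Saksena directed reduction the acetoxyborohydride binds the axial 5α-hydroxyl and delivers hydride intramolecularly to the α face of the C1 ketone, giving the equatorial 1β-alcohol (1,3-anti diol).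

Step 10
Reactants: 15 (1R,4aR,8R,8aS)-7,8-bis(dimethoxymethyl)-4,4,8a-trimethyl-1,2,3,4,4a,5,8,8a-octahydronaphthalene-1,4a-diol; 16 acryloyl chloride
Product: 17 (1R,4aR,8R,8aS)-7,8-bis(dimethoxymethyl)-4a-hydroxy-4,4,8a-trimethyl-1,2,3,4,4a,5,8,8a-octahydronaphthalen-1-yl prop-2-enoate
Conditions: Et3N, DMAP (10 mol%), CH2Cl2, 0 °C → rt
Reagents that add atoms: none
Why: DMAP-catalysed acylation takes place only at the secondary 1β-hydroxyl, because the tertiary C5 hydroxyl is too hindered to be acylated.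

Step 11
Reactants: 17 (1R,4aR,8R,8aS)-7,8-bis(dimethoxymethyl)-4a-hydroxy-4,4,8a-trimethyl-1,2,3,4,4a,5,8,8a-octahydronaphthalen-1-yl prop-2-enoate; 18 4-iodophenol
Product: 19 (1R,4aR,8R,8aS)-7,8-bis(dimethoxymethyl)-4a-hydroxy-4,4,8a-trimethyl-1,2,3,4,4a,5,8,8a-octahydronaphthalen-1-yl (2E)-3-(4-hydroxyphenyl)prop-2-enoate
Conditions: Pd(OAc)2 (5 mol%), P(o-tol)3 (10 mol%), Et3N, DMF, 80 °C
Reagents that add atoms: none
Why: Mizoroki–Heck arylation of the acrylate (oxidative addition of the aryl iodide to zerovalent palladium, syn insertion, syn β-hydride elimination) gives the (E)-cinnamate, the free phenol is tolerated, and the acetal at C11 keeps C9 from epimerising under base.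

Step 12
Reactants: 19 (1R,4aR,8R,8aS)-7,8-bis(dimethoxymethyl)-4a-hydroxy-4,4,8a-trimethyl-1,2,3,4,4a,5,8,8a-octahydronaphthalen-1-yl (2E)-3-(4-hydroxyphenyl)prop-2-enoate
Product: 20 (1R,4aR,8R,8aS)-7,8-diformyl-4a-hydroxy-4,4,8a-trimethyl-1,2,3,4,4a,5,8,8a-octahydronaphthalen-1-yl (2E)-3-(4-hydroxyphenyl)prop-2-enoate
Conditions: 0.5 M aq. HCl–THF (1:4), 0 °C → rt
Reagents that add atoms: water (O)
Why: Acid-catalysed acetal hydrolysis through oxocarbenium ions frees the C12 enal and the C11 aldehyde, with dilute acid and low temperature chosen so that C9 does not epimerise and the tertiary C5 hydroxyl does not eliminate.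

**Compound list**
1 | cyclohexane-1,3-dione | O=C1CCCC(=O)C1 | starting material
2 | (E)-4,4-dimethoxybut-2-enal | COC(OC)/C=C/C=O | starting material
3 | (4S)-4-(dimethoxymethyl)-2-hydroxy-2,3,4,6,7,8-hexahydro-5H-chromen-5-one (lactol, both C2 epimers) | OC1C[C@H](C(OC)OC)C2=C(CCCC2=O)O1 | intermediate
4 | (4S)-4-(dimethoxymethyl)-2-methoxy-2,3,4,6,7,8-hexahydro-5H-chromen-5-one (both C2 epimers) | COC1C[C@H](C(OC)OC)C2=C(CCCC2=O)O1 | intermediate
5 | (4S)-4-(dimethoxymethyl)-2-methoxy-6-methyl-2,3,4,6,7,8-hexahydro-5H-chromen-5-one (C2 and C6 epimers) | COC1C[C@H](C(OC)OC)C2=C(CCC(C)C2=O)O1 | intermediate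
6 | (4S)-4-(dimethoxymethyl)-2-methoxy-6,6-dimethyl-2,3,4,6,7,8-hexahydro-5H-chromen-5-one (both C2 epimers) | COC1C[C@H](C(OC)OC)C2=C(CCC(C)(C)C2=O)O1 | intermediate
7 | (4S)-5-allyl-4-(dimethoxymethyl)-2-methoxy-6,6-dimethyl-3,4,5,6,7,8-hexahydro-2H-chromen-5-ol (C2 and C5 epimers) | COC1C[C@H](C(OC)OC)C2=C(CCC(C)(C)C2(O)CC=C)O1 | intermediate
8 | 3-allyl-2-[(2S)-1,1-dimethoxy-4-oxobutan-2-yl]-4,4-dimethylcyclohex-2-en-1-one | C=CCC1=C([C@@H](C(OC)OC)CC=O)C(=O)CCC1(C)C | intermediate
9 | (3S)-3-(2-allyl-3,3-dimethyl-6-oxocyclohex-1-en-1-yl)-4,4-dimethoxy-2-methylidenebutanal | C=CCC1=C([C@@H](C(OC)OC)C(=C)C=O)C(=O)CCC1(C)C | intermediate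
10 | 3-allyl-4,4-dimethyl-2-[(2S)-1,1,4,4-tetramethoxy-3-methylidenebutan-2-yl]cyclohex-2-en-1-one | C=CCC1=C([C@@H](C(OC)OC)C(=C)C(OC)OC)C(=O)CCC1(C)C | intermediate
11 | (1S)-3-allyl-1,4,4-trimethyl-2-[(2R)-1,1,4,4-tetramethoxy-3-methylidenebutan-2-yl]cyclohex-2-en-1-ol (side chain unchanged in space; descriptor changes by priority only) | CC1(C)CC[C@](C)(O)C([C@@H](C(OC)OC)C(=C)C(OC)OC)=C1CC=C | intermediate
12 | (1S,2S,6R)-6-allyl-2,5,5-trimethyl-1-[(2S)-1,1,4,4-tetramethoxy-3-methylidenebutan-2-yl]-7-oxabicyclo[4.1.0]heptan-2-ol (epoxide and hydroxyl both α, C1 methyl β) | CC1(C)CC[C@](C)(O)[C@]2([C@@H](C(OC)OC)C(=C)C(OC)OC)O[C@]12CC=C | intermediate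
13 | (2R,3R)-3-allyl-3-hydroxy-2,4,4-trimethyl-2-[(2S)-1,1,4,4-tetramethoxy-3-methylidenebutan-2-yl]cyclohexan-1-one (C10 methyl β, C5 hydroxyl α) | CC1(C)CCC(=O)[C@](C)([C@@H](C(OC)OC)C(=C)C(OC)OC)[C@@]1(O)CC=C | intermediate
14 | (4aR,8S,8aR)-7,8-bis(dimethoxymethyl)-4a-hydroxy-4,4,8a-trimethyl-3,4,4a,5,8,8a-hexahydronaphthalen-1(2H)-one (trans-fused) | CC1(C)CCC(=O)[C@]2(C)[C@@H](C(OC)OC)C(C(OC)OC)=CC[C@@]12O | intermediate
15 | (1R,4aR,8R,8aS)-7,8-bis(dimethoxymethyl)-4,4,8a-trimethyl-1,2,3,4,4a,5,8,8a-octahydronaphthalene-1,4a-diol | CC1(C)CC[C@@H](O)[C@]2(C)[C@@H](C(OC)OC)C(C(OC)OC)=CC[C@@]12O | intermediate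
16 | acryloyl chloride | C=CC(=O)Cl | starting material
17 | (1R,4aR,8R,8aS)-7,8-bis(dimethoxymethyl)-4a-hydroxy-4,4,8a-trimethyl-1,2,3,4,4a,5,8,8a-octahydronaphthalen-1-yl prop-2-enoate | CC1(C)CC[C@@H](OC(=O)C=C)[C@]2(C)[C@@H](C(OC)OC)C(C(OC)OC)=CC[C@@]12O | intermediate
18 | 4-iodophenol | Oc1ccc(I)cc1 | starting material
19 | (1R,4aR,8R,8aS)-7,8-bis(dimethoxymethyl)-4a-hydroxy-4,4,8a-trimethyl-1,2,3,4,4a,5,8,8a-octahydronaphthalen-1-yl (2E)-3-(4-hydroxyphenyl)prop-2-enoate | CC1(C)CC[C@@H](OC(=O)/C=C/c2ccc(O)cc2)[C@]2(C)[C@@H](C(OC)OC)C(C(OC)OC)=CC[C@@]12O | intermediate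
20 | (1R,4aR,8R,8aS)-7,8-diformyl-4a-hydroxy-4,4,8a-trimethyl-1,2,3,4,4a,5,8,8a-octahydronaphthalen-1-yl (2E)-3-(4-hydroxyphenyl)prop-2-enoate (CNP0323926.1) | CC1(C)CC[C@@H](OC(=O)/C=C/c2ccc(O)cc2)[C@]2(C)[C@@H](C=O)C(C=O)=CC[C@@]12O | target

**Totals**
Total step count: 12. Longest linear sequence: 12.

**Steps most likely to fail**

The asymmetric methylation and epoxidation (step 6) may be slow or poorly face-selective, because the enone is tetrasubstituted, hindered and carries Lewis-basic acetals. The fallback gives up catalyst control and separates diastereomers. It sets out from 10: MeMgBr with CeCl3 in THF at −78 °C (organocerium 1,2-addition) gives 11 together with its C1 epimer (1R)-3-allyl-1,4,4-trimethyl-2-[(2R)-1,1,4,4-tetramethoxy-3-methylidenebutan-2-yl]cyclohex-2-en-1-ol F1, which is removed by chromatography (C9 is already fixed, so the two are diastereomers). Isolated 11 is then epoxidised with VO(acac)2 and TBHP in CH2Cl2 (hydroxyl-directed, syn), and the route is rejoined at 12.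

The semipinacol methyl shift (step 7, the proposed new method) may fail through cleavage of the C5–O bond instead, participation of an acetal oxygen at the C10 cation, or loss of an acetal to the Lewis acid. Its fallback uses known chemistry and avoids the rearrangement. It sets out from 10: Weitz–Scheffer epoxidation (TBHP, DBU, CH2Cl2) gives the epoxy ketone (1R,6R)-6-allyl-5,5-dimethyl-1-[(2S)-1,1,4,4-tetramethoxy-3-methylidenebutan-2-yl]-7-oxabicyclo[4.1.0]heptan-2-one F2, with the α-epoxide separated from its diastereomer. Reductive alkylation with Li/NH3 in THF at −78 °C then cleaves the C10–O bond to the enolate–alkoxide, which is trapped with MeI at C10 anti to the C5 alkoxide (chelate control of the Fráter–Seebach type). This comes back to the route at 13.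

The final hydrolysis (step 12) may epimerise C9, eliminate the C5 hydroxyl or stall at the hindered C11 acetal, on a substrate that also carries the phenolic cinnamate. The fallback changes the order and the coupling. It sets out from 17, whose acetals are hydrolysed first (wet silica gel with oxalic acid, CH2Cl2, rt) to (1R,4aR,8R,8aS)-7,8-diformyl-4a-hydroxy-4,4,8a-trimethyl-1,2,3,4,4a,5,8,8a-octahydronaphthalen-1-yl prop-2-enoate F3. The aryl group is then attached under base-free Heck–Matsuda conditions (Pd(OAc)2, MeOH, rt) with 4-hydroxybenzenediazonium tetrafluoroborate F4, made from 4-aminophenol with NaNO2 and HBF4. This comes back to the route at 20.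

Further compounds
F1 | step 6 | (1R)-3-allyl-1,4,4-trimethyl-2-[(2R)-1,1,4,4-tetramethoxy-3-methylidenebutan-2-yl]cyclohex-2-en-1-ol | CC1(C)CC[C@@](C)(O)C([C@@H](C(OC)OC)C(=C)C(OC)OC)=C1CC=C
F2 | step 7 | (1R,6R)-6-allyl-5,5-dimethyl-1-[(2S)-1,1,4,4-tetramethoxy-3-methylidenebutan-2-yl]-7-oxabicyclo[4.1.0]heptan-2-one | CC1(C)CCC(=O)[C@]2([C@@H](C(OC)OC)C(=C)C(OC)OC)O[C@]12CC=C
F3 | step 12 | (1R,4aR,8R,8aS)-7,8-diformyl-4a-hydroxy-4,4,8a-trimethyl-1,2,3,4,4a,5,8,8a-octahydronaphthalen-1-yl prop-2-enoate | CC1(C)CC[C@@H](OC(=O)C=C)[C@]2(C)[C@@H](C=O)C(C=O)=CC[C@@]12O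
F4 | step 12 | 4-hydroxybenzenediazonium tetrafluoroborate | N#[N+]c1ccc(O)cc1.F[B-](F)(F)F
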